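## Retrosynthetic overview

1. Target 15 (the gibberellin numbered 93 in the A series) ⇐ 14 ⇐ 13: the C-7 acid is unmasked last (allyl ester, palladium-catalysed deallylation), after fluoride removal of the 13-O-silyl group.
2. 13 ⇐ 12: the 2β,3β-oxirane comes from a 1β-hydroxy-2-ene by hydroxyl-directed epoxidation; 13-OH is masked so only 1-OH can direct.
3. 12 ⇐ 8 ⇐ 6: Wharton transposition of a 1β,2β-epoxy-3-ketone, itself made by nucleophilic epoxidation of the 1-en-3-one.
4. 6 ⇐ 4 ⇐ 3 ⇐ gibberellic acid 1: 13-O-silylation, allylic oxidation, allyl ester formation.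
5. Ring order: rings A to D, the γ-lactone and seven of the ten stereocentres come intact from 1. The only rings made are oxiranes: the 1,2-oxirane (step 4, opened in step 5), then the 2,3-oxirane (step 6).

Assumption: gibberellic acid, a bulk fermentation product sold by many suppliers, counts as the commercial starting material; α/β follow normal gibberellin usage (19→10 lactone bridge on the α face of ring A; H-5 and the 18-methyl on the β face).

## Route

Step 1
Reactants: 1 gibberellic acid (3β,13-dihydroxy-1,16-diene; C-7 acid; 19,10-lactone); 2 allyl bromide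
Product: 3 gibberellic acid allyl ester (C-7 allyl ester; 3β-OH and 13-OH free)
Conditions: allyl bromide, KHCO3, DMF, rt
Reagents that add atoms: allyl bromide, C=CCBr
Why: Carboxylate O-alkylation (SN2 on allyl bromide) is the reliable way to esterify the hindered C-7 acid, and bicarbonate in DMF is too weak to trigger the base-induced lactone rearrangement of ring A, so no stereocentre is touched.

Step 2
Reactants: 3 gibberellic acid allyl ester
Product: 4 3-dehydrogibberellic acid allyl ester (1-en-3-one; 13-OH free)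
Conditions: activated MnO2 (excess), CH2Cl2, rt
Reagents that add atoms: none
Why: Allylic oxidation with MnO2 converts only the secondary allylic 3β-alcohol into the enone, leaving the tertiary 13-OH, the lactone, the ester and both remaining alkenes alone.

Step 3
Reactants: 4 3-dehydrogibberellic acid allyl ester; 5 triethylsilyl trifluoromethanesulfonate (TESOTf)
Product: 6 13-O-triethylsilyl-3-dehydrogibberellic acid allyl ester
Conditions: TESOTf, 2,6-lutidine, CH2Cl2, −78 → 0 °C
Reagents that add atoms: triethylsilyl trifluoromethanesulfonate, CC[Si](CC)(CC)OS(=O)(=O)C(F)(F)F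
Why: Silyl triflate O-silylation caps the tertiary bridgehead 13-OH (the enone cannot enolise because C-4 and C-10 are quaternary), which later stops this allylic alcohol from directing epoxidation to the 16-ene.

Step 4
Reactants: 6 13-O-triethylsilyl-3-dehydrogibberellic acid allyl ester; 7 tert-butyl hydroperoxide
Product: 8 13-O-triethylsilyl 1β,2β-epoxy-3-ketone allyl ester (1β,2β-oxirane on the former enone of 6)
Conditions: t-BuOOH (decane), DBU, CH2Cl2, 0 °C → rt
Reagents that add atoms: tert-butyl hydroperoxide, CC(C)(C)OO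
Why: Weitz–Scheffer nucleophilic epoxidation: the peroxide anion adds axially to C-1 from the β face, away from the α-lactone bridge, and the enolate closes the oxirane on the same face (sets C-1 and C-2 as 1β,2β), while the anhydrous amidine base avoids retro-Claisen opening of the β-keto lactone.

Step 5
Reactants: 8 13-O-triethylsilyl 1β,2β-epoxy-3-ketone allyl ester; 9 hydrazine monohydrate
Product: 12 13-O-triethylsilyl 1β-hydroxy-2-ene allyl ester, via epoxy hydrazone 10 (not isolated), via alkenyl diazene 11 (not isolated)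
Conditions: N2H4·H2O, AcOH (cat.), MeOH, 0 °C → rt, under argon
Reagents that add atoms: none
Why: Wharton transposition: the epoxy hydrazone opens to the alkenyl diazene, which loses dinitrogen to leave the 2-ene, and the C-1–O bond is never broken, so the β-oxirane oxygen becomes the 1β-hydroxyl.

Step 6
Reactants: 12 13-O-triethylsilyl 1β-hydroxy-2-ene allyl ester; 7 tert-butyl hydroperoxide
Product: 13 13-O-triethylsilyl allyl ester of the target (1β-hydroxy-2β,3β-epoxide)
Conditions: VO(acac)2 (5 mol %), t-BuOOH (decane), CH2Cl2, 0 °C → rt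
Reagents that add atoms: tert-butyl hydroperoxide, CC(C)(C)OO
Why: Hydroxyl-directed vanadium-catalysed epoxidation: the pseudoaxial 1β-OH binds the metal and delivers oxygen syn, to the β face that is also remote from the lactone bridge (sets C-2 and C-3 as 2β,3β), while the 16-ene and the allyl group, which have no free directing hydroxyl, do not react.

Step 7
Reactants: 13 13-O-triethylsilyl allyl ester of the target
Product: 14 allyl ester of the target (1β,13-diol; 2β,3β-epoxide)
Conditions: TBAF, AcOH, THF, 0 °C → rt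
Reagents that add atoms: none
Why: Fluoride-driven desilylation (Si–F bond formation) frees the 13-OH, and the acetic acid buffer keeps the epoxide, lactone and ester away from basic alkoxide.

Step 8
Reactants: 14 allyl ester of the target
Product: 15 the target gibberellin (1β,13-dihydroxy-2β,3β-epoxy-16-ene; C-7 acid; 19,10-lactone)
Conditions: Pd(PPh3)4 (5 mol %), pyrrolidine, THF, rt; pH 4 work-up
Reagents that add atoms: none
Why: Tsuji–Trost deallylation: zerovalent palladium ionises the allyl ester to a π-allyl complex that pyrrolidine traps, freeing the acid under neutral conditions that spare the non-allylic oxirane, the lactone and the 16-ene.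

## Compound list

1 | gibberellic acid | C=C1C[C@]23C[C@@]1(O)CC[C@H]2[C@@]12OC(=O)[C@@](C)([C@H]1[C@@H]3C(=O)O)[C@@H](O)C=C2 | starting material
2 | allyl bromide | C=CCBr | starting material
3 | gibberellic acid allyl ester | C=C1C[C@]23C[C@@]1(O)CC[C@H]2[C@@]12OC(=O)[C@@](C)([C@H]1[C@@H]3C(=O)OCC=C)[C@@H](O)C=C2 | intermediate
4 | 3-dehydrogibberellic acid allyl ester (1-en-3-one) | C=C1C[C@]23C[C@@]1(O)CC[C@H]2[C@@]12OC(=O)[C@@](C)([C@H]1[C@@H]3C(=O)OCC=C)C(=O)C=C2 | intermediate
5 | triethylsilyl trifluoromethanesulfonate | CC[Si](CC)(CC)OS(=O)(=O)C(F)(F)F | starting material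
6 | 13-O-triethylsilyl-3-dehydrogibberellic acid allyl ester | C=C1C[C@]23C[C@@]1(O[Si](CC)(CC)CC)CC[C@H]2[C@@]12OC(=O)[C@@](C)([C@H]1[C@@H]3C(=O)OCC=C)C(=O)C=C2 | intermediate
7 | tert-butyl hydroperoxide | CC(C)(C)OO | starting material
8 | 13-O-triethylsilyl 1β,2β-epoxy-3-ketone allyl ester | C=C1C[C@]23C[C@@]1(O[Si](CC)(CC)CC)CC[C@H]2[C@@]12OC(=O)[C@@](C)([C@H]1[C@@H]3C(=O)OCC=C)C(=O)[C@H]1O[C@H]12 | intermediate
9 | hydrazine monohydrate | NN.O | starting material
10 | epoxy hydrazone of 8 (formed in the flask in step 5, hydrazone geometry not defined) | C=C1C[C@]23C[C@@]1(O[Si](CC)(CC)CC)CC[C@H]2[C@@]12OC(=O)[C@@](C)([C@H]1[C@@H]3C(=O)OCC=C)C(=NN)[C@H]1O[C@H]12 | intermediate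
11 | 3-diazenyl-2-en-1β-ol (alkenyl diazene, formed in the flask in step 5) | C=C1C[C@]23C[C@@]1(O[Si](CC)(CC)CC)CC[C@H]2[C@@]12OC(=O)[C@@](C)([C@H]1[C@@H]3C(=O)OCC=C)C(N=N)=C[C@H]2O | intermediate
12 | 13-O-triethylsilyl 1β-hydroxy-2-ene allyl ester | C=C1C[C@]23C[C@@]1(O[Si](CC)(CC)CC)CC[C@H]2[C@@]12OC(=O)[C@@](C)([C@H]1[C@@H]3C(=O)OCC=C)C=C[C@H]2O | intermediate
13 | 13-O-triethylsilyl allyl ester of the target (1β-hydroxy-2β,3β-epoxide) | C=C1C[C@]23C[C@@]1(O[Si](CC)(CC)CC)CC[C@H]2[C@@]12OC(=O)[C@@](C)([C@H]1[C@@H]3C(=O)OCC=C)[C@H]1O[C@H]1[C@H]2O | intermediate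
14 | allyl ester of the target | C=C1C[C@]23C[C@@]1(O)CC[C@H]2[C@@]12OC(=O)[C@@](C)([C@H]1[C@@H]3C(=O)OCC=C)[C@H]1O[C@H]1[C@H]2O | intermediate
15 | the target gibberellin (1β,13-dihydroxy-2β,3β-epoxy-16-ene; C-7 acid; 19,10-lactone) | C=C1C[C@]23C[C@@]1(O)CC[C@H]2[C@@]12OC(=O)[C@@](C)([C@H]1[C@@H]3C(=O)O)[C@H]1O[C@H]1[C@H]2O | target

## Step count and risks

Total step count: 8. Longest linear sequence: 8 (fully linear from 1).

Steps most likely to fail:

Step 4 (nucleophilic epoxidation of the β-keto lactone enone). The peroxide anion may attack the C-3 carbonyl and cleave the β-keto lactone, or the face selectivity may be poor. The fallback sets out from 3 and comes back at 8, replacing the nucleophilic epoxidation with an electrophilic, hydroxyl-directed one. Compound 3 is bis-silylated (TESOTf, 2,6-lutidine) to the 3β,13-bis(triethylsilyl) ether F1. The secondary allylic silyl ether is then cleaved selectively (PPTS, MeOH, 0 °C) to give the 13-O-triethylsilyl 3β-alcohol F2. Epoxidation with VO(acac)2 and t-BuOOH, directed syn by the pseudoaxial 3β-OH, gives the 1β,2β-epoxy-3β-alcohol F3. Dess–Martin periodinane (NaHCO3, CH2Cl2) then oxidises F3 to epoxy ketone 8, so no peroxide anion ever meets a β-keto lactone.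

Step 5 (Wharton transposition). The hydrazone nitrogen can cyclise onto the lactone carbonyl (pyrazolone formation), or hydrazine can attack the lactone. The fallback sets out from 8 and comes back at 12, replacing the hydrazone chemistry with a radical oxirane opening. Luche reduction (NaBH4, CeCl3·7H2O, MeOH, −78 °C) gives the 1β,2β-epoxy-3-alcohol F4; either C-3 epimer serves because C-3 becomes trigonal. Acylation with 1,1'-thiocarbonyldiimidazole (DMAP, toluene, 60 °C) gives the imidazolylthiocarbonate F5. Bu3SnH with AIBN (toluene, 80 °C) then generates the C-3 radical, which opens the adjacent oxirane; the resulting 1β-alkoxyl radical is reduced by the tin hydride to give 12 with C-1 unchanged.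

Step 6 (directed epoxidation). The hindered allylic alcohol may be oxidised to the enone by the vanadium peroxide instead of being epoxidised, or the reaction may stall. The fallback sets out from 12 and comes back at 13, using that enone on purpose. Dess–Martin periodinane gives the 2-en-1-one F6. Nucleophilic epoxidation (t-BuOOH, DBU, CH2Cl2) on the β face, away from the lactone bridge, gives the 2β,3β-epoxy-1-ketone F7. Reduction with LiBH(s-Bu)3 (THF, −78 °C) should deliver hydride equatorially from the α face, anti to the oxirane oxygen, to give the axial 1β-alcohol 13; this facial preference is argued by analogy with 3-oxo gibberellins and is the least certain point of the three fallbacks.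

## Further compounds

F1 | step 4 | allyl ester of 3,13-bis-O-triethylsilyl gibberellic acid | C=C1C[C@]23C[C@@]1(O[Si](CC)(CC)CC)CC[C@H]2[C@@]12OC(=O)[C@@](C)([C@H]1[C@@H]3C(=O)OCC=C)[C@@H](O[Si](CC)(CC)CC)C=C2
F2 | step 4 | allyl ester of 13-O-triethylsilyl gibberellic acid (free 3β-OH) | C=C1C[C@]23C[C@@]1(O[Si](CC)(CC)CC)CC[C@H]2[C@@]12OC(=O)[C@@](C)([C@H]1[C@@H]3C(=O)OCC=C)[C@@H](O)C=C2
F3 | step 4 | allyl ester of 13-O-triethylsilyl-1β,2β-epoxy-1,2-dihydrogibberellic acid (1β,2β-epoxy-3β-ol) | C=C1C[C@]23C[C@@]1(O[Si](CC)(CC)CC)CC[C@H]2[C@@]12OC(=O)[C@@](C)([C@H]1[C@@H]3C(=O)OCC=C)[C@@H](O)[C@H]1O[C@H]12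
F4 | step 5 | 13-O-triethylsilyl-1β,2β-epoxy-3-ol allyl ester (both C-3 epimers) | C=C1C[C@]23C[C@@]1(O[Si](CC)(CC)CC)CC[C@H]2[C@@]12OC(=O)[C@@](C)([C@H]1[C@@H]3C(=O)OCC=C)C(O)[C@H]1O[C@H]12
F5 | step 5 | 3-O-(imidazol-1-ylthiocarbonyl) derivative of the epoxy alcohol (both C-3 epimers) | C=C1C[C@]23C[C@@]1(O[Si](CC)(CC)CC)CC[C@H]2[C@@]12OC(=O)[C@@](C)([C@H]1[C@@H]3C(=O)OCC=C)C(OC(=S)n1ccnc1)[C@H]1O[C@H]12
F6 | step 6 | 13-O-triethylsilyl-2-en-1-one allyl ester | C=C1C[C@]23C[C@@]1(O[Si](CC)(CC)CC)CC[C@H]2[C@@]12OC(=O)[C@@](C)([C@H]1[C@@H]3C(=O)OCC=C)C=CC2=O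
F7 | step 6 | 13-O-triethylsilyl-2β,3β-epoxy-1-ketone allyl ester | C=C1C[C@]23C[C@@]1(O[Si](CC)(CC)CC)CC[C@H]2[C@@]12OC(=O)[C@@](C)([C@H]1[C@@H]3C(=O)OCC=C)[C@H]1O[C@H]1C2=O
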